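Readings and results come from a simulation from invented constants.

Read at 1.0 min, this flask should show the left hand ahead. Read at 10 min, two chemists disagree about it.

in all of them: left-handed substrate 0.78 M; right-handed substrate 0.78 M

| run | solid reagent | remark | time |
|---|---|---|---|
| red | 2 equiv | the very flask that is asked about, followed so far |  |
| flask | 2.00 equiv |  | 10 min |

red run (percent of the left-handed substrate and right-handed substrate together charged)

| time / s | left-handed product / % | right-handed product / % | left-handed substrate / % |
|---|---|---|---|
| 25.0 | 4 | 6 | 46 |
| 50.0 | 11 | 8 | 35 |
| 80.0 | 12 | 8 | 27 |
| 90.0 | 18 | 10 | 26 |
| 120 | 21 | 15 | 20 |

(standard deviation of a reading: 2 percentage points)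

- coupling partner is single-handed; left-handed substrate and right-handed substrate are mirror images of each other, charged as a racemate, each of them at the stated concentration
- as a solid, counted per litre of solution: solid reagent
- the analysis behind the earlier runs scatters by 2 percentage points, standard deviation
- steps under discussion: coupling partner + left-handed substrate -> left-handed product; coupling partner + right-handed substrate -> right-handed product; left-handed substrate <-> achiral form; right-handed substrate <-> achiral form; achiral form -> waste; achiral form -> side product; solid reagent <-> coupling partner; left-handed product <-> right-handed product
- at the start none of the solid reagent is in solution
- what has gone into achiral form counts as reacted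
- an excess is the difference of the two amounts in percent of their sum
- an excess is below zero if the other one leads
- the handed part of coupling partner does not stay in what it makes, so the products of the two hands are mirror images too

* excess of left-handed product over right-handed product in the product at 1.0 min
* excess of left-handed product over right-handed product in the product at 10 min
* part of the left-handed substrate and right-handed substrate charged together that has reacted at 10 min

The red run is this same flask, followed so far. At 120 s it reads left-handed product 21% against right-handed product 15%, an excess of 16.7% by reading, with the scatter of small numbers.

The first chemist, who made the forecast, argues from the race. The left hand couples faster, with a selectivity factor of about 1.5, and the lead shrinks gradually: “Kinetic resolution erodes as the slower hand catches up”. The forecast says 18% early, 9% late and 98% reacted.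

The second chemist accepts the early number and counts instead. One coupling partner makes one product. So the solid reagent charged, over both substrates together, gives a cover of 100%, a ceiling on the product. Where the cover falls short of the substrate, the partner is the limiting reagent. Here it does not fall short.

The readings also give the left-handed substrate a half-life of about 1.32 min, and 10 min holds 7.58 of those. Both hands can therefore finish. Finishing alone does not make the products equal. But the steps under discussion include left-handed product going to right-handed product and back, and the two are mirror images, so a pair that interconverts comes to rest at equal amounts. On that ground the second chemist puts the late excess close to zero, well below the forecast. This is a judgement, with no rate for that step behind it.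

The flask gives 30.5%, 0.677% and 96.1%. The early excess is higher than the forecast's, and the late one is far lower.

    coupling partner + left-handed substrate → left-handed product (k = 0.0210 L mol⁻¹ s⁻¹)
    coupling partner + right-handed substrate → right-handed product (k = 0.00980 L mol⁻¹ s⁻¹)
    left-handed substrate ⇌ achiral form (K = 1.50, k = 0.00180 s⁻¹)
    right-handed substrate ⇌ achiral form (K = 1.50, k = 0.00180 s⁻¹)
    achiral form → waste (k = 9.30 × 10⁻⁴ s⁻¹)
    achiral form → side product (k = 0.00170 s⁻¹)
    solid reagent ⇌ coupling partner, rate k7*(cs7 - [coupling partner]) while solid is left; crystals form when [coupling partner] > cs7 (solubility = 0.530 M, k = 0.0370 s⁻¹)
    left-handed product ⇌ right-handed product (k = 0.00150 s⁻¹)

At 10 min the left-handed substrate couples 3.8 times faster than it passes into the achiral form, counting the forward step. The cover of 100% less the 79.0% of product leaves 21 percentage points, and the 0.327 M of coupling partner still standing is 21.0% of the substrate charged. The first chemist's lasting lead belongs to the neighbour flask with 0.800 equiv: its cover is 40.0%, its product 39.8%, its coupling partner 0.00240 M, and its late excess 5.99%.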